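**Retrosynthetic overview**
1. The target is achiral and no ring is formed: both benzene rings come from one commercial arene, atraric acid (methyl 2,4-dihydroxy-3,6-dimethylbenzoate).
2. Key disconnection: the depside aryl ester C(=O)–O bond, giving the ring A acid (2,4-dimethoxy-3,6-dimethylbenzoic acid) and the ring B phenol (benzyl 2,4-dihydroxy-3,6-dimethylbenzoate).
3. Ring A acid: atraric acid, double O-methylation, then ester hydrolysis.
4. Ring B phenol: atraric acid, ester cleavage to the free acid, then carboxylate benzylation; both phenols stay free and only the unchelated 4-OH is acylated.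
5. Order: the two halves in parallel, TFAA-mediated esterification, final hydrogenolysis of the benzyl ester.

Assumption: the target SMILES has no stereocentre, so it defines one achiral compound and no stereocontrol is needed; atraric acid is taken as commercially available.

**Route**

Step 1
Reactants: 1 methyl 2,4-dihydroxy-3,6-dimethylbenzoate (atraric acid)
Product: 2 methyl 2,4-dimethoxy-3,6-dimethylbenzoate
Conditions: MeI (5 equiv), K2CO3 (4 equiv), DMF, 40 °C, 18 h
Reagents that add atoms: iodomethane (MeI), CI
Why: Williamson ether synthesis; K2CO3 in DMF ionises both phenols (the chelated 2-OH needs the excess MeI and warmth) while the hindered methyl ester is untouched.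

Step 2
Reactants: 2 methyl 2,4-dimethoxy-3,6-dimethylbenzoate
Product: 4 2,4-dimethoxy-3,6-dimethylbenzoic acid, via potassium carboxylate 3 (not isolated)
Conditions: KOH (6 equiv), DMSO/H2O 4:1, 100 °C, 4 h; then 2 M HCl, 0 °C
Reagents that add atoms: potassium hydroxide (KOH), [K+].[OH-]
Why: Saponification (BAC2) of a di-ortho-substituted ester is driven by poorly solvated hydroxide in aqueous DMSO, the aryl methyl ethers are inert, and cold acidification frees the acid.

Step 3
Reactants: 1 methyl 2,4-dihydroxy-3,6-dimethylbenzoate (atraric acid)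
Product: 6 2,4-dihydroxy-3,6-dimethylbenzoic acid, via acylium hydrogensulfate 5 (not isolated)
Conditions: conc. H2SO4, 0 °C → rt, 1 h; pour onto ice, filter cold
Reagents that add atoms: water, O
Why: Unimolecular acid-mediated ester cleavage (AAC1): the two ortho substituents block the tetrahedral pathway, the ortho and para hydroxyls stabilise the acylium ion, and water captures it on quenching without the hot alkali that decarboxylates this acid.

Step 4
Reactants: 6 2,4-dihydroxy-3,6-dimethylbenzoic acid
Product: 8 benzyl 2,4-dihydroxy-3,6-dimethylbenzoate, via potassium carboxylate 7 (not isolated)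
Conditions: KHCO3 (1.2 equiv), BnBr (1.05 equiv), DMF, rt, 16 h, N2
Reagents that add atoms: benzyl bromide (BnBr), BrCc1ccccc1
Why: Carboxylate O-alkylation (SN2); KHCO3 deprotonates only the carboxylic acid, so both phenols stay free and no heating is needed.

Step 5
Reactants: 4 2,4-dimethoxy-3,6-dimethylbenzoic acid; 8 benzyl 2,4-dihydroxy-3,6-dimethylbenzoate
Product: 10 benzyl 4-[(2,4-dimethoxy-3,6-dimethylbenzoyl)oxy]-2-hydroxy-3,6-dimethylbenzoate (benzyl diffractaate), via mixed trifluoroacetic anhydride 9 (not isolated)
Conditions: TFAA (5 equiv), toluene, rt, 3 h; aq. NaHCO3 work-up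
Reagents that add atoms: none
Why: Mixed-anhydride esterification: the hindered, electron-rich acid gives an acylium-like mixed anhydride that acylates the free 4-OH, whereas the 2-OH is hydrogen-bonded to the ester carbonyl and flanked on both sides.

Step 6
Reactants: 10 benzyl diffractaate
Product: 11 diffractaic acid
Conditions: H2 (1 atm), 10% Pd/C (palladium metal on charcoal), EtOAc, rt, 2 h
Reagents that add atoms: none
Why: Catalytic hydrogenolysis cleaves only the benzylic C–O bond; the aryl ester, methyl ethers and phenol are inert.

**Compound list**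
1 | methyl 2,4-dihydroxy-3,6-dimethylbenzoate (atraric acid) | COC(=O)c1c(C)cc(O)c(C)c1O | starting material
2 | methyl 2,4-dimethoxy-3,6-dimethylbenzoate | COC(=O)c1c(C)cc(OC)c(C)c1OC | intermediate
3 | potassium 2,4-dimethoxy-3,6-dimethylbenzoate | COc1cc(C)c(C(=O)[O-])c(OC)c1C.[K+] | intermediate (not isolated)
4 | 2,4-dimethoxy-3,6-dimethylbenzoic acid | COc1cc(C)c(C(=O)O)c(OC)c1C | intermediate
5 | 2,4-dihydroxy-3,6-dimethylbenzoylium hydrogensulfate | Cc1cc(O)c(C)c(O)c1C#[O+].OS(=O)(=O)[O-] | intermediate (not isolated)
6 | 2,4-dihydroxy-3,6-dimethylbenzoic acid | Cc1cc(O)c(C)c(O)c1C(=O)O | intermediate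
7 | potassium 2,4-dihydroxy-3,6-dimethylbenzoate | Cc1cc(O)c(C)c(O)c1C(=O)[O-].[K+] | intermediate (not isolated)
8 | benzyl 2,4-dihydroxy-3,6-dimethylbenzoate | Cc1cc(O)c(C)c(O)c1C(=O)OCc1ccccc1 | intermediate
9 | 2,4-dimethoxy-3,6-dimethylbenzoic trifluoroacetic anhydride | COc1cc(C)c(C(=O)OC(=O)C(F)(F)F)c(OC)c1C | intermediate (not isolated)
10 | benzyl 4-[(2,4-dimethoxy-3,6-dimethylbenzoyl)oxy]-2-hydroxy-3,6-dimethylbenzoate | COc1cc(C)c(C(=O)Oc2cc(C)c(C(=O)OCc3ccccc3)c(O)c2C)c(OC)c1C | intermediate
11 | diffractaic acid, 4-[(2,4-dimethoxy-3,6-dimethylbenzoyl)oxy]-2-hydroxy-3,6-dimethylbenzoic acid | COc1cc(C)c(C(=O)Oc2cc(C)c(C(=O)O)c(O)c2C)c(OC)c1C | target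

**Totals**
Total step count: 6.
Longest linear sequence: 4 steps (1 → 2 → 4 → 10 → 11; the ring B branch 1 → 6 → 8 → 10 → 11 is equally long).

**Steps most likely to fail, with fallbacks**

Step 3 (ester cleavage of 1 in conc. H2SO4). The risks are sulfonation of the activated ring at C-5 and decarboxylation of the β-resorcylic acid 6 during work-up. The fallback sets out from 1 and comes back at 6. It uses the decarboxylation on purpose and then puts the carboxyl group back under basic conditions. Compound 1 is boiled in aq. KOH under N2, then acidified with HCl and warmed, so that hydrolysis and loss of CO2 run together and give 2,5-dimethylresorcinol F1. Kolbe–Schmitt carboxylation of F1 (KHCO3, CO2 1 atm, glycerol, 120 °C) can only occur at the two equivalent free positions ortho to a hydroxyl and gives the potassium salt 7. Cold dilute HCl liberates 6 from 7, and step 4 follows as written.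

Step 5 (depside coupling). Both partners are hindered, and under TFAA the phenol may be trifluoroacetylated or ring B may be C-acylated. The fallback sets out from 4 and comes back at 10. It replaces acid-mediated acyl transfer by acylation of a phenoxide. Acid 4 is converted with (COCl)2 and catalytic DMF in CH2Cl2 into 2,4-dimethoxy-3,6-dimethylbenzoyl chloride F2. F2 is then stirred with 8 and K2CO3 in acetone (rt to reflux). Only the more acidic, unchelated 4-OH of 8 is ionised, so O-acylation there gives 10.

Step 2 (saponification of the di-ortho-substituted ester 2). The reaction may stall, and harsher forcing may start to cleave the ortho methyl ether. The fallback sets out from 8 and comes back at 4. It avoids hydrolysis of a hindered methyl ester altogether. Compound 8 is methylated on both phenols (MeI, K2CO3, DMF, 40 °C) to give benzyl 2,4-dimethoxy-3,6-dimethylbenzoate F3. Hydrogenolysis of F3 (H2, 10% Pd/C, EtOAc, rt) delivers acid 4 under neutral conditions.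

**Further compounds**
F1 | step 3 | 2,5-dimethylresorcinol (2,5-dimethylbenzene-1,3-diol) | Cc1cc(O)c(C)c(O)c1
F2 | step 5 | 2,4-dimethoxy-3,6-dimethylbenzoyl chloride | COc1cc(C)c(C(Cl)=O)c(OC)c1C
F3 | step 2 | benzyl 2,4-dimethoxy-3,6-dimethylbenzoate | COc1cc(C)c(C(=O)OCc2ccccc2)c(OC)c1C
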